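**Small charge.** A small charge of solid reagent is where I start: beta holds 0.120 M of it, alpha 0.200 M, and the two flasks differ in nothing else.

| setting | birch | ash | beta | alpha | eta | delta |
|---|---|---|---|---|---|---|
| left-handed substrate | 0.067 M | 0.050 M | 0.10 M | 0.10 M | 0.10 M | 0.10 M |
| right-handed substrate | 0.067 M | 0.050 M | 0.10 M | 0.10 M | 0.10 M | 0.10 M |
| solid reagent | 0.12 M | 0.12 M | 0.120 M | 0.200 M | 0.250 M | 0.400 M |
| remark | run made earlier | run made earlier |  |  |  |  |
| time |  |  | 2.5 min | 2.5 min | 2.5 min | 2.5 min |

| run | time / s | left-handed product / % | right-handed product / % | left-handed substrate / % |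
|---|---|---|---|---|
| birch | 10.0 | 1.2 | 1.1 | 47.2 |
| birch | 15.0 | 4.0 | 1.3 | 46.3 |
| birch | 20.0 | 5.4 | 3.5 | 44.3 |
| birch | 30.0 | 8.6 | 5.4 | 38.8 |
| ash | 10.0 | 1.9 | 0.2 | 48.2 |
| ash | 15.0 | 3.3 | 2.8 | 44.6 |
| ash | 20.0 | 5.6 | 3.4 | 43.9 |
| ash | 30.0 | 9.7 | 6.7 | 39.2 |

(scatter of a reading: 0.5 percentage points)

1. excess of left-handed product over right-handed product at the end for beta, alpha, eta, delta, in this order
2. the shape of the row from first to last (falls all the way / hardly changes / rises, then falls / rises all the way / falls, then rises)

- partner is single-handed; left-handed substrate and right-handed substrate are mirror images of each other, charged as a racemate, each of them at the stated concentration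
- solid reagent is a solid; its amount is given per volume of the solution
- what was read earlier has a scatter of 0.5 percentage points, one standard deviation
- at the start none of the solid reagent is in solution
- an excess is the difference of the two amounts in percent of their sum
- "hardly changes" means that all values lie within two and a half points (for a concentration: within two and a half percent of the largest)
- the handed part of partner does not stay in what it makes, so the products of the two hands are mirror images too

**Reading runs.** Birch and ash show 14.0 % and 16.4 % of the charge as product at 30.0 s, from different substrate charges, so I treat the loss as pseudo-first-order in substrate. Mean product climbs from 2.20 % at 10.0 s to 15.2 % at 30.0 s, which reads as a pace of 0.00713 s⁻¹. Left-handed over right-handed product at 30.0 s reads 1.51, my selectivity factor.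

**The demand.** I ask what the end must be. At that pace I reckon a flask charged like beta, alpha, eta or delta at 64.0 % conversion by 2.5 min, and at one partner per substrate that takes 0.128 M; this amount is the demand, the reagent the substrates ask for within the run.

**Two neighbours.** Alpha, eta and delta are each charged above the demand, so I put them on one curve, assuming that extra solid does not raise the dissolved level. That assumption is untested. Beta is charged below it, which makes the reagent its limiting reagent, and I stop it at 60.0 % conversion. With my selectivity factor, the excess is 12.8 % for beta and 12.1 % for the others. Beta stands slightly higher, and I expect a flat row.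

**The forecast.** It gives 14.8 %, 13.9 %, 13.9 % and 13.8 %, shape hardly changes: “Higher loadings stay near 14%, so the row hardly changes.”

**The result.** The flasks give 18.0 %, 16.2 %, 16.2 % and 16.2 %, shape hardly changes, with alpha above my excess.

    partner + left-handed substrate → left-handed product (k = 0.350 L mol⁻¹ s⁻¹)
    partner + right-handed substrate → right-handed product (k = 0.215 L mol⁻¹ s⁻¹)
    left-handed substrate ⇌ achiral form (K = 0.0388, k = 0.0121 s⁻¹)
    right-handed substrate ⇌ achiral form (K = 0.0388, k = 0.0121 s⁻¹)
    achiral form → waste (k = 5.04 × 10⁻⁴ s⁻¹)
    achiral form → decomposed reagent (k = 0.00388 s⁻¹)
    solid reagent ⇌ partner, rate k7*(cs7 - [partner]) while solid is left; crystals form when [partner] > cs7 (solubility = 0.0620 M, k = 0.0411 s⁻¹)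

**Supply and use.** In beta, 95 % of the going into solution is done by 1.25 min, more than the 69 % of the reaction to right-handed product, each as a share of its turnover up to 2.5 min. At 2.50 min beta has 0 % of its solid reagent left and partner at 0.00577 M against alpha's 0.0433 M, and the products of alpha stand for 0.144 M of partner used, above the demand, those of beta for 0.114 M, below it.

The readings stem from a simulated flask with made-up constants.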